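**Retrosynthetic overview**

- 14 ⇒ 10: the propanoyl group (ring B) and the butanoyl group (ring A) are removed from C1 of each ring, leaving the symmetrical methylenebis(filicinic acid) 10; forward these are two Friedel–Crafts C-acylations.
- Feature the strategy rests on: with C1 the acyl-bearing carbon, C2/C6 its flanking carbonyl carbons, C3 the CMe2 carbon, C4 the next carbonyl carbon and C5 the carbon on the bridging CH2, each ring holds an isopropyl ketone (C3–C4–C5) and a malonyl unit (C2–C1–C6), and C5–CH2–C5′ is the middle of 2,8-dimethylnonane-3,7-dione.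
- 10 ⇒ 7 + 2 × 8: C2–C3 and C5–C6 are cut in both rings; forward, rings A and B form together in one operation from bis(silyl enol ether) 7 and malonyl dichloride.
- 7 ⇒ 5 (1,4-hydrosilylation puts each enol ether on the isopropylidene side) ⇒ 3 (Weinreb ketone synthesis) ⇒ glutaryl dichloride 1.

Key step: step 4

Remark: the enolised triketone rings of 10, 12 and 14 are drawn as the dienol tautomer of the target SMILES; the tautomers interconvert and count as one compound, and the target has no stereocentre.

**Route**

Step 1
Reactants: 1 glutaryl dichloride; 2 N,O-dimethylhydroxylamine hydrochloride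
Product: 3 N1,N5-dimethoxy-N1,N5-dimethylpentanediamide
Conditions: MeNH(OMe)·HCl (2.2 equiv), pyridine (4.5 equiv), CH2Cl2, 0 °C → rt
Reagents that add atoms: N,O-dimethylhydroxylamine hydrochloride (2), CNOC.Cl
Why: Nucleophilic acyl substitution of both acid chlorides by the hydroxylamine (Weinreb amide formation), with pyridine taking up the HCl.

Step 2
Reactants: 3 N1,N5-dimethoxy-N1,N5-dimethylpentanediamide; 4 isopropenylmagnesium bromide
Product: 5 2,8-dimethylnona-1,8-diene-3,7-dione
Conditions: CH2=C(Me)MgBr (2.6 equiv), THF, 0 °C; inverse quench into cold 1 M HCl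
Reagents that add atoms: isopropenylmagnesium bromide (4), CC(=C)[Mg]Br
Why: Weinreb ketone synthesis, in which each magnesium-chelated tetrahedral adduct survives until hydrolysis so that no tertiary alcohol forms, and the acidic inverse quench protonates the liberated MeNH(OMe) before it can add to the new enones.

Step 3
Reactants: 5 2,8-dimethylnona-1,8-diene-3,7-dione; 6 triethylsilane
Product: 7 2,8-dimethyl-3,7-bis(triethylsilyloxy)nona-2,7-diene
Conditions: Et3SiH (2.3 equiv), RhCl(PPh3)3 (1 mol %), PhH, 60 °C, Ar; filtration through Celite in pentane, short-path distillation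
Reagents that add atoms: triethylsilane (6), CC[SiH](CC)CC
Why: Rhodium-catalysed 1,4-hydrosilylation of an enone by a monohydrosilane delivers H to each terminal CH2 and silicon to oxygen, so each enol ether double bond lies on the isopropylidene side, and no E/Z question arises because that carbon carries two methyl groups.

Step 4
Reactants: 7 2,8-dimethyl-3,7-bis(triethylsilyloxy)nona-2,7-diene; 8 malonyl dichloride
Product: 10 2,2'-methylenebis(3,5-dihydroxy-4,4-dimethylcyclohexa-2,5-dien-1-one), via open-chain bis(keto acid chloride) 9 (not isolated)
Conditions: 7 added to ClCOCH2COCl (2.1 equiv), Et2O, −20 °C → rt; then NaOMe, MeOH, 0 °C → rt; aq HCl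
Reagents that add atoms: malonyl dichloride (8), ClC(=O)CC(Cl)=O
Why: Each Me2C= enol ether carbon (the future C3) adds to one acyl chloride of 8 (or to the chlorocarbonylketene formed from it) and loses Et3SiCl, which sets the C2–C3 bond and the quaternary carbon and leaves keto acid chloride 9; its C4 ketone has no hydrogen left on the C3 side, enolises toward C5, and C5 attacks the second acyl chloride to make C5–C6. The closest known reaction is the Effenberger annulation of ketone enol ethers with malonyl dichloride, which gives phloroglucinols from simple enol ethers and bicyclo[3.3.1]nonane-2,4,9-triones from tetrasubstituted cyclohexenyl enol ethers; here it runs at both ends of one chain and stops at the trione (filicinic acid) level because C3 carries no hydrogen. Ring A and ring B each close by a 6-(enolendo)-exo-trig acyl substitution, and no stereocentre is formed. The step needs closure through carbon and one malonyl unit per ketone: the hydrosilylation has fixed each enol ether on the isopropylidene side so the first acylation can only take place at C3, closure within one ketone gives a six-membered ring while bridging the two ends would give a ten-membered one, and 8 is kept near two equivalents because the product enols can be acylated by it. The methoxide stage turns any enol lactone from closure through oxygen and any uncyclised acid chloride (as its methyl ester) into the carbocycle by ring opening and Claisen condensation, the doubly enolised trione salt being the thermodynamic sink, and base-induced exchange of the methylene bridge is degenerate for this symmetrical product.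

Step 5
Reactants: 10 2,2'-methylenebis(3,5-dihydroxy-4,4-dimethylcyclohexa-2,5-dien-1-one); 11 butanoyl chloride
Product: 12 2-butanoyl-6-[(2,4-dihydroxy-3,3-dimethyl-6-oxocyclohexa-1,4-dien-1-yl)methyl]-3,5-dihydroxy-4,4-dimethylcyclohexa-2,5-dien-1-one
Conditions: n-PrCOCl (0.8 equiv), TiCl4 (3 equiv), CH2Cl2, 0 °C → rt; cold aq HCl; recovered 10 recycled
Reagents that add atoms: butanoyl chloride (11), CCCC(Cl)=O
Why: Friedel–Crafts C-acylation of the enolised triketone at its only free ring CH (C1, between C2 and C6), with the acyl chloride kept limiting because the two rings are equivalent, so that mainly mono-ketone 12 should form and be separable from recovered 10 and from diacylated material by polarity.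

Step 6
Reactants: 12 2-butanoyl-6-[(2,4-dihydroxy-3,3-dimethyl-6-oxocyclohexa-1,4-dien-1-yl)methyl]-3,5-dihydroxy-4,4-dimethylcyclohexa-2,5-dien-1-one; 13 propanoyl chloride
Product: 14 2-butanoyl-6-[(2,4-dihydroxy-3,3-dimethyl-6-oxo-5-propanoylcyclohexa-1,4-dien-1-yl)methyl]-3,5-dihydroxy-4,4-dimethylcyclohexa-2,5-dien-1-one (target)
Conditions: EtCOCl (1.5 equiv), TiCl4 (3 equiv), CH2Cl2, 0 °C, short reaction time; cold aq HCl
Reagents that add atoms: propanoyl chloride (13), CCC(Cl)=O
Why: The same Friedel–Crafts C-acylation at the last free C1–H, that of ring B, since ring A is fully substituted and deactivated by its acyl group, and the cold, base-free conditions are chosen to keep the methylene bridge from exchanging.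

**Compound list**

1 | glutaryl dichloride (pentanedioyl dichloride) | ClC(=O)CCCC(Cl)=O | starting material
2 | N,O-dimethylhydroxylamine hydrochloride | CNOC.Cl | starting material
3 | N1,N5-dimethoxy-N1,N5-dimethylpentanediamide | CON(C)C(=O)CCCC(=O)N(C)OC | intermediate
4 | isopropenylmagnesium bromide (prop-1-en-2-ylmagnesium bromide) | CC(=C)[Mg]Br | starting material
5 | 2,8-dimethylnona-1,8-diene-3,7-dione | CC(=C)C(=O)CCCC(=O)C(C)=C | intermediate
6 | triethylsilane | CC[SiH](CC)CC | starting material
7 | 2,8-dimethyl-3,7-bis(triethylsilyloxy)nona-2,7-diene | CC(C)=C(O[Si](CC)(CC)CC)CCCC(O[Si](CC)(CC)CC)=C(C)C | intermediate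
8 | malonyl dichloride (propanedioyl dichloride) | ClC(=O)CC(Cl)=O | starting material
9 | 4,4,10,10-tetramethyl-3,5,9,11-tetraoxotridecanedioyl dichloride | ClC(=O)CC(=O)C(C)(C)C(=O)CCCC(=O)C(C)(C)C(=O)CC(Cl)=O | intermediate
10 | 2,2'-methylenebis(3,5-dihydroxy-4,4-dimethylcyclohexa-2,5-dien-1-one), methylenebis(filicinic acid) | O=C1C=C(O)C(C)(C)C(O)=C1CC1=C(O)C(C)(C)C(O)=CC1=O | intermediate
11 | butanoyl chloride | CCCC(Cl)=O | starting material
12 | 2-butanoyl-6-[(2,4-dihydroxy-3,3-dimethyl-6-oxocyclohexa-1,4-dien-1-yl)methyl]-3,5-dihydroxy-4,4-dimethylcyclohexa-2,5-dien-1-one | CCCC(=O)C1=C(O)C(C)(C)C(O)=C(CC2=C(O)C(C)(C)C(O)=CC2=O)C1=O | intermediate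
13 | propanoyl chloride | CCC(Cl)=O | starting material
14 | 2-butanoyl-6-[(2,4-dihydroxy-3,3-dimethyl-6-oxo-5-propanoylcyclohexa-1,4-dien-1-yl)methyl]-3,5-dihydroxy-4,4-dimethylcyclohexa-2,5-dien-1-one | CCCC(=O)C1=C(O)C(C)(C)C(O)=C(CC2=C(O)C(C)(C)C(O)=C(C(=O)CC)C2=O)C1=O | target

**Step count**

Total steps: 6. Longest linear sequence: 6 steps (1 → 3 → 5 → 7 → 10 → 12 → 14).

**Steps most likely to fail**

Step 4. The HCl released on ring closure may protodesilylate enol ether that has not yet been acylated, closure may go through oxygen, and the product enols may be acylated further by malonyl dichloride. Fallback, setting out from 7 and coming back at 10: the two bonds of each ring are made in separate operations. ZnCl2-promoted C-acylation of 7 with methyl 3-chloro-3-oxopropanoate (a monofunctional malonyl half-ester chloride) in CH2Cl2/Et2O should give dimethyl 4,4,10,10-tetramethyl-3,5,9,11-tetraoxotridecanedioate F1. NaOMe in MeOH then closes both rings by Claisen (Dieckmann-type) condensation of each C5 methylene onto its ester, and acidification gives 10.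

Step 5. The two rings are identical and electronically independent, so double acylation competes with mono-acylation at any useful conversion, and acylation on oxygen may intervene. Fallback, setting out from 10 and coming back at 14 (12 and step 6 are bypassed): ring discrimination is given up.
- One portion of 10 is acylated on both rings with excess 11 and TiCl4 to 2,2'-methylenebis(6-butanoyl-3,5-dihydroxy-4,4-dimethylcyclohexa-2,5-dien-1-one) F2.
- A second portion is acylated with excess 13 to 2,2'-methylenebis(3,5-dihydroxy-4,4-dimethyl-6-propanoylcyclohexa-2,5-dien-1-one) F3.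
- Equimolar F2 and F3 are equilibrated in dilute aqueous NaOH at room temperature, where the methylene bridge opens and re-forms by retro-Michael/Michael addition (the rottlerone change of methylene-bridged acylphloroglucinols).
- The crossed product 14 is separated by reversed-phase chromatography, and F2 and F3 are returned to the equilibration.

Step 6. Under TiCl4 and HCl the methylene bridge may exchange between rings, scrambling 12 and 14 toward the symmetrical diacyl compounds, or the acyl group may end up on oxygen. Fallback, setting out from 12 and coming back at 14: acid-free acylation by acyl transfer. Propanoic acid, DCC and DMAP in CH2Cl2 at room temperature should first give the enol ester 4-[(5-butanoyl-2,4-dihydroxy-3,3-dimethyl-6-oxocyclohexa-1,4-dien-1-yl)methyl]-5-hydroxy-6,6-dimethyl-3-oxocyclohexa-1,4-dien-1-yl propanoate F4. DMAP then moves the acyl group in the same flask from oxygen to the free ring carbon (1,3-acyl migration through the acylpyridinium/enolate pair), giving 14.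

**Further compounds**

F1 | step 4 | dimethyl 4,4,10,10-tetramethyl-3,5,9,11-tetraoxotridecanedioate | COC(=O)CC(=O)C(C)(C)C(=O)CCCC(=O)C(C)(C)C(=O)CC(=O)OC
F2 | step 5 | 2,2'-methylenebis(6-butanoyl-3,5-dihydroxy-4,4-dimethylcyclohexa-2,5-dien-1-one) | CCCC(=O)C1=C(O)C(C)(C)C(O)=C(CC2=C(O)C(C)(C)C(O)=C(C(=O)CCC)C2=O)C1=O
F3 | step 5 | 2,2'-methylenebis(3,5-dihydroxy-4,4-dimethyl-6-propanoylcyclohexa-2,5-dien-1-one) | CCC(=O)C1=C(O)C(C)(C)C(O)=C(CC2=C(O)C(C)(C)C(O)=C(C(=O)CC)C2=O)C1=O
F4 | step 6 | 4-[(5-butanoyl-2,4-dihydroxy-3,3-dimethyl-6-oxocyclohexa-1,4-dien-1-yl)methyl]-5-hydroxy-6,6-dimethyl-3-oxocyclohexa-1,4-dien-1-yl propanoate | CCCC(=O)C1=C(O)C(C)(C)C(O)=C(CC2=C(O)C(C)(C)C(OC(=O)CC)=CC2=O)C1=O
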